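**Retrosynthetic overview**
- The target (hyperforin-type core with a (2R)-2-methylbutanoyl group) is traced back to a tetraene by threefold olefin cross-metathesis. In that tetraene the two ring prenyls and the homoprenyl terminus are carried as allyl and but-3-enyl groups.
- The tetraene is traced back to a dearomatized acylphloroglucinol by the biosynthesis-type ring closure, run as a three-component cascade. A free dimethylallyl cation attacks the only trisubstituted alkene, and the acyl-bearing ring carbon captures the tertiary cation. This forms two C–C bonds and three stereocenters.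
- The dearomatized precursor comes from asymmetric palladium-catalysed dearomative allylation of a 3,5-diallyl acylphloroglucinol with an E-dienyl carbonate. This sets the first ring stereocenter, which relays to the other three.
- The building blocks are phloroglucinol, (R)-2-methylbutanoic acid, allyl bromide, and a carbonate made from hex-1-en-5-yne by methylalumination.
- Ring order: the acylphloroglucinol ring (bought as phloroglucinol) comes first; the bridging carbocycle is closed in the penultimate step.

Assumption: (R)-2-methylbutanoic acid, the side-chain configuration encoded in the target SMILES, is bought as the single enantiomer.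
Locants for the bicyclic compounds follow their names: C1 is the allyl/prenyl bridgehead, C5 the acyl bridgehead, C6 the quaternary methyl carbon, C7 the prenylated CH, C9 the bridging ketone.

**Step 1**
Reactants: 1 (R)-2-methylbutanoic acid; 2 phloroglucinol (benzene-1,3,5-triol)
Product: 4 (2R)-2-methyl-1-(2,4,6-trihydroxyphenyl)butan-1-one, via (R)-2-methylbutanoyl chloride 3 (not isolated)
Conditions: (COCl)2 (1.05 equiv), DMF (cat.), CH2Cl2, 0 °C to rt; then 2 (1.0 equiv), AlCl3 (3.5 equiv), PhNO2–CH2Cl2, 0 °C to rt, 12 h; aq. HCl
Reagents that add atoms: none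
Why: Friedel–Crafts C-acylation of the very electron-rich arene stops at the mono-ketone because the chelated aryl ketone deactivates the ring; the side-chain stereocenter comes from 1 and is kept by working at or below room temperature (ee to be checked by chiral HPLC).

**Step 2**
Reactants: 4 (2R)-2-methyl-1-(2,4,6-trihydroxyphenyl)butan-1-one; 5 allyl bromide (3-bromoprop-1-ene)
Product: 6 (2R)-2-methyl-1-[2,4,6-trihydroxy-3,5-di(prop-2-en-1-yl)phenyl]butan-1-one
Conditions: 5 (2.1 equiv), 10% aq. KOH (3 equiv), 0 °C, 2 h; then 2 M HCl
Reagents that add atoms: none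
Why: Double C-allylation of the ambident phloroglucinolate (aqueous hydroxide favours C- over O-alkylation, as in deoxyhumulone-type syntheses) fills both free ring positions; no stereocenter is formed, and the monosubstituted allyl groups are chosen because they are inert toward the prenyl cation of step 6.

**Step 3**
Reactants: 7 hex-1-en-5-yne
Product: 10 (2E)-3-methylhepta-2,6-dien-1-ol, via alkenyldimethylalane 8 (not isolated), via lithium alkenylaluminate 9 (not isolated)
Conditions: AlMe3 (2 equiv), Cp2ZrCl2 (0.2 equiv), CH2Cl2, 0 °C to rt; volatiles removed; n-BuLi (1.0 equiv), THF–hexane, −78 to 0 °C; (CH2O)n (3 equiv), rt; aq. HCl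
Reagents that add atoms: trimethylaluminium, C[Al](C)C; formaldehyde (as paraformaldehyde), C=O
Why: Negishi zirconium-catalysed carboalumination adds methyl and aluminium syn across the terminal alkyne (much faster than across the terminal alkene), and hydroxymethylation of the aluminate with retention fixes the E-trisubstituted alkene.

**Step 4**
Reactants: 10 (2E)-3-methylhepta-2,6-dien-1-ol
Product: 11 methyl (2E)-3-methylhepta-2,6-dien-1-yl carbonate
Conditions: ClCO2Me (1.3 equiv), pyridine (2 equiv), CH2Cl2, 0 °C
Reagents that add atoms: methyl chloroformate, COC(=O)Cl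
Why: Plain O-acylation gives the allylic carbonate, whose ionization in step 5 releases CO2 and methoxide as the only base; alkene geometry is untouched.

**Step 5**
Reactants: 6 (2R)-2-methyl-1-[2,4,6-trihydroxy-3,5-di(prop-2-en-1-yl)phenyl]butan-1-one; 11 methyl (2E)-3-methylhepta-2,6-dien-1-yl carbonate
Product: 12 (6R)-3,5-dihydroxy-2-[(2R)-2-methylbutanoyl]-6-[(2E)-3-methylhepta-2,6-dien-1-yl]-4,6-di(prop-2-en-1-yl)cyclohexa-2,4-dien-1-one (descriptor for the tautomer drawn)
Conditions: Pd2(dba)3·CHCl3 (2.5 mol%), DACH-phenyl Trost ligand (7 mol%, used as whichever enantiomer delivers 12), 11 (1.05 equiv), CH2Cl2, 0 °C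
Reagents that add atoms: none
Why: Proposed new method: a desymmetrizing dearomative Tsuji–Trost allylic alkylation in which zerovalent palladium ionizes 11, the methoxide formed deprotonates 6, O-allylation stays reversible, and the phenolate attacks the CH2 allyl terminus from one of its two equivalent allyl-bearing ring carbons inside the chiral ligand pocket, giving the linear E product and the quaternary stereocenter C6 (the step is written for the ligand enantiomer that gives 6R rather than 6S; the (2R)-acyl group makes the two outcomes diastereomers, readable by NMR and enrichable by chromatography; E geometry holds because syn/anti exchange would need a tertiary sigma-allyl palladium); closest known reactions are the palladium/Trost-ligand intermolecular asymmetric allylic dearomatization of substituted naphthols, ligand-controlled linear prenylation and geranylation of oxindoles, and the racemic dearomative C-allylation of 3,5-dialkyl acylphloroglucinols.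

**Step 6**
Reactants: 12 (6R)-3,5-dihydroxy-2-[(2R)-2-methylbutanoyl]-6-[(2E)-3-methylhepta-2,6-dien-1-yl]-4,6-di(prop-2-en-1-yl)cyclohexa-2,4-dien-1-one; 13 2-methylbut-3-en-2-ol
Product: 16 (1R,5S,6R,7S)-6-(but-3-en-1-yl)-4-hydroxy-6-methyl-7-(3-methylbut-2-en-1-yl)-5-[(2R)-2-methylbutanoyl]-1,3-di(prop-2-en-1-yl)bicyclo[3.3.1]non-3-ene-2,9-dione, via dimethylallyl cation 14 (not isolated), via tertiary C6 carbocation 15 (not isolated)
Conditions: 13 (1.3 equiv, added over 2 h), (PhO)2P(O)OH (10 mol%), 1,1,1,3,3,3-hexafluoropropan-2-ol–CH2Cl2 (1:4), −20 to 0 °C, stopped at about 70% conversion; pH 7 buffer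
Reagents that add atoms: none
Why: Proposed new method: a prenyl-cation-initiated cation–olefin cyclization in which acid-catalysed ionization of 13 gives cation 14, which adds at the CH terminus of the only trisubstituted alkene of 12 (the three monosubstituted alkenes are about four orders of magnitude less nucleophilic toward allyl cations), and the tertiary cation 15 is captured in the chair-folded chain by the acyl-bearing ring carbon, the terminus of the cross-conjugated dienol, whose attack leaves a fully conjugated protonated vinylogous acid (the fluorinated alcohol hydrogen-bonds the oxygens and tertiary enol ethers can re-ionize, which disfavours O-capture); anti addition across the E-alkene through the chair with the new prenyl equatorial sets C7 (S), C6 (R, methyl axial and butenyl equatorial) and C5 (S) from the existing C1 stereocenter; closest known reactions are Lewis-acid additions of allyl cations to trisubstituted alkenes, the cationic closure of dearomatized acylphloroglucinols carrying a tertiary cation precursor to the type A bicyclo[3.3.1]nonane core, and the prenyltransferase step of the biosynthesis.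

**Step 7**
Reactants: 16 (1R,5S,6R,7S)-6-(but-3-en-1-yl)-4-hydroxy-6-methyl-7-(3-methylbut-2-en-1-yl)-5-[(2R)-2-methylbutanoyl]-1,3-di(prop-2-en-1-yl)bicyclo[3.3.1]non-3-ene-2,9-dione; 17 2-methylbut-2-ene
Product: 18 (1R,5S,6R,7S)-4-hydroxy-6-methyl-1,3,7-tris(3-methylbut-2-en-1-yl)-6-(4-methylpent-3-en-1-yl)-5-[(2R)-2-methylbutanoyl]bicyclo[3.3.1]non-3-ene-2,9-dione (target)
Conditions: second-generation Hoveyda–Grubbs catalyst RuCl2(H2IMes)(=CH-C6H4-2-OiPr) (2 × 7.5 mol%), 1,4-benzoquinone (10 mol%), 17 (100 equiv), CH2Cl2, 40 °C, sealed tube, argon, dark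
Reagents that add atoms: 2-methylbut-2-ene (the second and third molecules of 17), CC=C(C)C
Why: Threefold olefin cross-metathesis with the balance 16 + 3 × 17 → 18 + 3 propene, in which each of the three monosubstituted alkenes takes an isopropylidene unit from its own molecule of 17 (one molecule stands on the Reactants line and the two further molecules on the reagent line), so the two allyl groups become prenyl and the but-3-enyl group becomes 4-methylpent-3-enyl, the large excess of the trisubstituted partner drives all three exchanges to completion, the C7 prenyl only exchanges degenerately, and no stereocenter is touched.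

**Compound list**
1 | (R)-2-methylbutanoic acid | CC[C@@H](C)C(=O)O | starting material
2 | phloroglucinol (benzene-1,3,5-triol) | Oc1cc(O)cc(O)c1 | starting material
3 | (R)-2-methylbutanoyl chloride (not isolated) | CC[C@@H](C)C(=O)Cl | intermediate
4 | (2R)-2-methyl-1-(2,4,6-trihydroxyphenyl)butan-1-one | CC[C@@H](C)C(=O)c1c(O)cc(O)cc1O | intermediate
5 | allyl bromide (3-bromoprop-1-ene) | C=CCBr | starting material
6 | (2R)-2-methyl-1-[2,4,6-trihydroxy-3,5-di(prop-2-en-1-yl)phenyl]butan-1-one | CC[C@@H](C)C(=O)c1c(O)c(CC=C)c(O)c(CC=C)c1O | intermediate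
7 | hex-1-en-5-yne | C=CCCC#C | starting material
8 | dimethyl[(1E)-2-methylhexa-1,5-dien-1-yl]alumane (not isolated) | C[Al](C)/C=C(\C)CCC=C | intermediate
9 | lithium butyl(dimethyl)[(1E)-2-methylhexa-1,5-dien-1-yl]aluminate (not isolated) | [Li+].CCCC[Al-](C)(C)/C=C(\C)CCC=C | intermediate
10 | (2E)-3-methylhepta-2,6-dien-1-ol | OC/C=C(\C)CCC=C | intermediate
11 | methyl (2E)-3-methylhepta-2,6-dien-1-yl carbonate | COC(=O)OC/C=C(\C)CCC=C | intermediate
12 | (6R)-3,5-dihydroxy-2-[(2R)-2-methylbutanoyl]-6-[(2E)-3-methylhepta-2,6-dien-1-yl]-4,6-di(prop-2-en-1-yl)cyclohexa-2,4-dien-1-one | CC[C@@H](C)C(=O)C1=C(O)C(CC=C)=C(O)[C@@](CC=C)(C/C=C(\C)CCC=C)C1=O | intermediate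
13 | 2-methylbut-3-en-2-ol | CC(C)(O)C=C | starting material
14 | dimethylallyl cation, 3-methylbut-2-en-1-ylium (not isolated) | CC(C)=C[CH2+] | intermediate
15 | tertiary carbocation from 12: prenyl on side-chain C2 (S), positive charge on side-chain C3 (not isolated) | CC[C@@H](C)C(=O)C1=C(O)C(CC=C)=C(O)[C@@](CC=C)(C[C@H](CC=C(C)C)[C+](C)CCC=C)C1=O | intermediate
16 | (1R,5S,6R,7S)-6-(but-3-en-1-yl)-4-hydroxy-6-methyl-7-(3-methylbut-2-en-1-yl)-5-[(2R)-2-methylbutanoyl]-1,3-di(prop-2-en-1-yl)bicyclo[3.3.1]non-3-ene-2,9-dione | CC[C@@H](C)C(=O)[C@]12C(=O)[C@](CC=C)(C[C@H](CC=C(C)C)[C@@]1(C)CCC=C)C(=O)C(CC=C)=C2O | intermediate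
17 | 2-methylbut-2-ene | CC=C(C)C | starting material
18 | (1R,5S,6R,7S)-4-hydroxy-6-methyl-1,3,7-tris(3-methylbut-2-en-1-yl)-6-(4-methylpent-3-en-1-yl)-5-[(2R)-2-methylbutanoyl]bicyclo[3.3.1]non-3-ene-2,9-dione | CC[C@@H](C)C(=O)[C@]12C(=O)[C@](CC=C(C)C)(C[C@H](CC=C(C)C)[C@@]1(C)CCC=C(C)C)C(=O)C(CC=C(C)C)=C2O | target

**Step count**
Total steps: 7. Longest linear sequence: 5 (steps 1, 2, 5, 6, 7; the carbonate branch, steps 3, 4, 5, 6, 7, is equally long).

**Steps most likely to fail, with fallbacks**

Step 6 is the most exposed. The intermolecular initiation has no direct precedent. The prenyl cation may alkylate the enolized triketone directly at carbon or oxygen. Cation 15 may be captured by oxygen, or at the allyl-bearing ring carbon to give the type B skeleton. The new prenyl alkene of 16 can be prenylated again. If the cation lives long enough for bond rotation, C6/C7 control erodes.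
The fallback sets out from 12 and comes back at 18. Treating 12 with N-(phenylselanyl)phthalimide and SnCl4 in CH2Cl2 at −78 °C forms the seleniranium ion reversibly, and only at the trisubstituted alkene. Anti capture by the acyl-bearing ring carbon through the same chair (phenylseleno-carbocyclization of an alkenyl β-dicarbonyl) gives the 7-phenylselanyl analogue of 16 F1. Keck radical allylation in neat allyltributylstannane with AIBN at 80 °C delivers allyl from the open exo face and gives the 7-allyl analogue of 16 F2; the stannane is used neat to outrun 5-exo closure of the C7 radical onto the neighbouring alkenes. Cross-metathesis of the four terminal alkenes of F2 with 17 (four molecules consumed, used in large excess) under the step 7 conditions gives 18.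

Step 5 is next. The level and sense of induction are unknown for this nucleophile, and reversible ionization of C-allyl groups by zerovalent palladium could scramble substituents or erode selectivity.
The fallback sets out from 6 and 10 and comes back at 12; it replaces asymmetric catalysis by diastereomer separation. PBr3 in Et2O at 0 °C converts 10 into (2E)-1-bromo-3-methylhepta-2,6-diene F3. Alkylation of 6 with F3 and NaOMe in MeOH at 0 °C (the classical lupulone-type dearomative C-alkylation) gives 12 and its C6 epimer F4 in about equal amounts. The two are diastereomers because of the (2R)-acyl group; they are separated by preparative HPLC and F4 is discarded.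

Step 7 is third. The free vinylogous acid can bind ruthenium, three metathesis events must all go to completion, allyl-to-propenyl isomerization is possible, and the product is sensitive to air and light.
The fallback sets out from 16 and comes back at 18; it masks the acid first. Me3SiCHN2 in toluene–MeOH gives the 4-O-methyl ether of 16 F5 and its regioisomeric methyl enol ether F6, which are carried on together. Cross-metathesis with 17 as in step 7 (three molecules of 17 per substrate molecule) gives the 4-O-methyl ether of 18 F7 and its regioisomer F8. LiCl in DMSO at 120 °C cleaves both vinylogous esters to 18.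

**Further compounds**
F1 | step 6 | 7-phenylselanyl analogue of 16 (selenium equatorial at C7; C1, C5, C6 arranged as in 16) | CC[C@@H](C)C(=O)[C@]12C(=O)[C@](CC=C)(C[C@H]([Se]c3ccccc3)[C@@]1(C)CCC=C)C(=O)C(CC=C)=C2O
F2 | step 6 | 7-allyl analogue of 16, (1R,5S,6R,7S)-6-(but-3-en-1-yl)-4-hydroxy-6-methyl-5-[(2R)-2-methylbutanoyl]-1,3,7-tri(prop-2-en-1-yl)bicyclo[3.3.1]non-3-ene-2,9-dione | CC[C@@H](C)C(=O)[C@]12C(=O)[C@](CC=C)(C[C@H](CC=C)[C@@]1(C)CCC=C)C(=O)C(CC=C)=C2O
F3 | step 5 | (2E)-1-bromo-3-methylhepta-2,6-diene | BrC/C=C(\C)CCC=C
F4 | step 5 | C6 epimer of 12, (6S)-3,5-dihydroxy-2-[(2R)-2-methylbutanoyl]-6-[(2E)-3-methylhepta-2,6-dien-1-yl]-4,6-di(prop-2-en-1-yl)cyclohexa-2,4-dien-1-one | CC[C@@H](C)C(=O)C1=C(O)C(CC=C)=C(O)[C@](CC=C)(C/C=C(\C)CCC=C)C1=O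
F5 | step 7 | 4-O-methyl ether of 16 (4-methoxy in place of 4-hydroxy) | CC[C@@H](C)C(=O)[C@]12C(=O)[C@](CC=C)(C[C@H](CC=C(C)C)[C@@]1(C)CCC=C)C(=O)C(CC=C)=C2OC
F6 | step 7 | regioisomeric methyl enol ether of 16 (methoxy on the enone carbon next to the allyl bridgehead, ketone next to the acyl bridgehead) | CC[C@@H](C)C(=O)[C@]12C(=O)[C@](CC=C)(C[C@H](CC=C(C)C)[C@@]1(C)CCC=C)C(OC)=C(CC=C)C2=O
F7 | step 7 | 4-O-methyl ether of 18 | CC[C@@H](C)C(=O)[C@]12C(=O)[C@](CC=C(C)C)(C[C@H](CC=C(C)C)[C@@]1(C)CCC=C(C)C)C(=O)C(CC=C(C)C)=C2OC
F8 | step 7 | regioisomeric methyl enol ether of 18 (methoxy on the enone carbon next to the prenyl bridgehead) | CC[C@@H](C)C(=O)[C@]12C(=O)[C@](CC=C(C)C)(C[C@H](CC=C(C)C)[C@@]1(C)CCC=C(C)C)C(OC)=C(CC=C(C)C)C2=O
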